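**Plan**
Labels: rings A to E follow the chain from the 2,4,6-trihydroxyphenyl end (A) to the 3,4,5-trihydroxyphenyl end (E). B1 carries O–A, B3 and B4 carry OH, B5 carries O–C; C1 carries O–B, C2 carries O–D; D1 carries O–C, D4 carries O–E; E1 carries O–D and E4 lies para to it.
Cuts: each of the four ether bridges is cut at the ring carbon that can be made electrophilic, first O–E1, then O–D1, last O–B5 and O–B1 as a pair. The hydroxyls travel as methyl ethers and the C2 oxygen as a benzyl ether.
Enabling feature: the oxygen-bearing carbon B4 sits para to B1 and ortho to both B5 and B3. A single CHO on B4 of a trifluorinated ring B therefore switches on all three C–F carbons for SNAr, and it is afterwards traded for the B4 oxygen by aryl migration to peroxide oxygen. D4/D1 and E4/E1 repeat the para relation.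
Forward: no ring is closed; five intact benzene rings are strung together. The order is ring C phenol (steps 1–3), A + B + C in one flask (step 4), tidying of ring B and release of the C2 phenol (steps 5–8), ring D (steps 9–10), ring E (steps 11–12), global demethylation (step 13).
Stereochemistry: the target has no stereocentre and its ether axes rotate freely, so no stereocontrol is required.

Key step: step 4

Assumption: the four aromatic building blocks that enter as starting materials are taken as purchasable, and all phenoxide chemistry is run under argon because the polyalkoxyphenoxides oxidise easily in air.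

Step 1
Reactants: 1 2,3,4-trimethoxyphenol
Product: 3 2-hydroxy-3,4,5-trimethoxybenzaldehyde, via magnesium-bound salicyl alcohol 2 (not isolated)
Conditions: MgCl2, Et3N, (CH2O)n, MeCN, reflux; aq. HCl work-up
Reagents that add atoms: paraformaldehyde (reacts as formaldehyde), C=O
Why: Casnati–Skattebøl ortho-formylation, in which the magnesium phenoxide binds formaldehyde and delivers it to the only free ortho carbon, and a second formaldehyde oxidises the benzylic alkoxide 2 to the aldehyde by hydride transfer, so one regioisomer is expected.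

Step 2
Reactants: 3 2-hydroxy-3,4,5-trimethoxybenzaldehyde
Product: 4 2-(benzyloxy)-3,4,5-trimethoxybenzaldehyde
Conditions: BnBr, K2CO3, DMF, 60 °C
Reagents that add atoms: benzyl bromide, BrCc1ccccc1
Why: Williamson etherification of the acidic salicylaldehyde hydroxyl puts a hydrogenolysable group on the oxygen that later becomes the C2–O–D1 bridge and leaves the methyl ethers and the aldehyde untouched.

Step 3
Reactants: 4 2-(benzyloxy)-3,4,5-trimethoxybenzaldehyde
Product: 6 2-(benzyloxy)-3,4,5-trimethoxyphenol, via ring C aryl formate 5 (not isolated)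
Conditions: mCPBA, CH2Cl2, 0 °C to rt; aq. Na2S2O3/NaHCO3 wash; then K2CO3 (cat.), MeOH, rt
Reagents that add atoms: mCPBA, OOC(=O)c1cccc(Cl)c1
Why: Baeyer–Villiger oxidation in its Dakin-type form, in which the aryl group enriched by ortho and para alkoxy donors migrates in the Criegee adduct in preference to hydride, and the formate keeps the electron-rich phenol masked until the peracid is washed out and mild methanolysis frees it.

Step 4
Reactants: 7 2,4,6-trifluorobenzaldehyde; 8 2,4,6-trimethoxyphenol; 6 2-(benzyloxy)-3,4,5-trimethoxyphenol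
Product: 10 2-[2-(benzyloxy)-3,4,5-trimethoxyphenoxy]-6-fluoro-4-(2,4,6-trimethoxyphenoxy)benzaldehyde, via para-substituted difluoroaldehyde 9 (not isolated)
Conditions: 8 (1.0 equiv), Cs2CO3, DMF, slow addition to 7 at −20 °C, then to rt; then 6 (1.0 equiv), Cs2CO3, same flask, 60 °C, argon
Reagents that add atoms: none
Why: Each C–O bond arises by addition–elimination: the phenoxide adds to a C–F carbon to give a Meisenheimer anion whose charge is taken up by the B4 formyl group, and loss of fluoride restores the arene. The closest known reaction type is the stepwise SNAr of polyfluorinated benzaldehydes with phenoxides, a standard entry to diaryl ethers. No ring is closed and no stereocentre is created, so only site selectivity and the degree of substitution matter. The first substitution must occur at the para fluorine (B1), which is secured by the two ortho methoxy groups of 8 that clash with the formyl group on ortho approach, by the loosely paired caesium phenoxide in DMF that offers no carbonyl-chelated delivery to the ortho sites, and by slow addition of one equivalent at low temperature. In 9 the two remaining fluorines are equivalent, so the less encumbered phenoxide of 6 can give only one constitution, and it should choose a C–F carbon over the far less electrophilic C–OAr carbon B1, which leaves the newly made ether in place. Every aryloxy group introduced lowers the electrophilicity of ring B, so with one equivalent of 6 at 60 °C the reaction should halt at 10 with the B3 fluorine intact.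

Step 5
Reactants: 10 2-[2-(benzyloxy)-3,4,5-trimethoxyphenoxy]-6-fluoro-4-(2,4,6-trimethoxyphenoxy)benzaldehyde
Product: 11 2-[2-(benzyloxy)-3,4,5-trimethoxyphenoxy]-6-methoxy-4-(2,4,6-trimethoxyphenoxy)benzaldehyde
Conditions: NaOMe, MeOH/THF, rt to 45 °C
Reagents that add atoms: sodium methoxide, [Na+].[O-]C
Why: SNAr of the last fluoride, still ortho to the formyl group, by small hard methoxide; the C–F carbon is far more electrophilic than the two C–OAr carbons, so the diaryl ethers should persist, and hemiacetal formation at the aldehyde is reversible.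

Step 6
Reactants: 11 2-[2-(benzyloxy)-3,4,5-trimethoxyphenoxy]-6-methoxy-4-(2,4,6-trimethoxyphenoxy)benzaldehyde
Product: 13 2-[2-(benzyloxy)-3,4,5-trimethoxyphenoxy]-6-methoxy-4-(2,4,6-trimethoxyphenoxy)phenol, via ring B aryl formate 12 (not isolated)
Conditions: mCPBA (1.1 equiv), CH2Cl2, 0 °C to rt; aq. Na2S2O3/NaHCO3 wash; then K2CO3 (cat.), MeOH/THF, rt, argon
Reagents that add atoms: mCPBA, OOC(=O)c1cccc(Cl)c1
Why: Baeyer–Villiger (Dakin-type) oxidation of a 2,4,6-trioxygenated benzaldehyde, the best case for aryl migration, turns the spent activating group into the B4 oxygen, and removing the acceptor before the C2 phenol is freed also excludes a later Smiles migration of ring B.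

Step 7
Reactants: 13 2-[2-(benzyloxy)-3,4,5-trimethoxyphenoxy]-6-methoxy-4-(2,4,6-trimethoxyphenoxy)phenol
Product: 14 2-(benzyloxy)-1-[2,3-dimethoxy-5-(2,4,6-trimethoxyphenoxy)phenoxy]-3,4,5-trimethoxybenzene
Conditions: MeI, K2CO3, DMF, rt
Reagents that add atoms: iodomethane, CI
Why: Williamson methylation of the only free hydroxyl ensures that the C2 phenol released next is the sole nucleophile, and methyl is chosen because it falls in the final global cleavage.

Step 8
Reactants: 14 2-(benzyloxy)-1-[2,3-dimethoxy-5-(2,4,6-trimethoxyphenoxy)phenoxy]-3,4,5-trimethoxybenzene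
Product: 15 6-[2,3-dimethoxy-5-(2,4,6-trimethoxyphenoxy)phenoxy]-2,3,4-trimethoxyphenol
Conditions: H2 (1 atm), 10% Pd/C, EtOAc/MeOH, rt
Reagents that add atoms: none
Why: Catalytic hydrogenolysis cleaves the single benzylic C–O bond, while aryl methyl ethers and diaryl ethers are inert to H2 over palladium on carbon and no other reducible group is left.

Step 9
Reactants: 15 6-[2,3-dimethoxy-5-(2,4,6-trimethoxyphenoxy)phenoxy]-2,3,4-trimethoxyphenol; 16 4-fluoro-2,6-dimethoxybenzaldehyde
Product: 17 4-{6-[2,3-dimethoxy-5-(2,4,6-trimethoxyphenoxy)phenoxy]-2,3,4-trimethoxyphenoxy}-2,6-dimethoxybenzaldehyde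
Conditions: 16 (1.5 equiv), Cs2CO3, DMSO, 110–120 °C, argon
Reagents that add atoms: none
Why: SNAr through a Meisenheimer anion stabilised by the para formyl group; both methoxy groups of 16 are meta to the C–F carbon and so feed no charge onto the carbon attacked, that site is sterically open, and the naked caesium phenoxide in hot DMSO compensates for the crowding around the C2 oxygen.

Step 10
Reactants: 17 4-{6-[2,3-dimethoxy-5-(2,4,6-trimethoxyphenoxy)phenoxy]-2,3,4-trimethoxyphenoxy}-2,6-dimethoxybenzaldehyde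
Product: 19 4-{6-[2,3-dimethoxy-5-(2,4,6-trimethoxyphenoxy)phenoxy]-2,3,4-trimethoxyphenoxy}-2,6-dimethoxyphenol, via ring D aryl formate 18 (not isolated)
Conditions: mCPBA (1.1 equiv), CH2Cl2, 0 °C; aq. Na2S2O3/NaHCO3 wash; then K2CO3 (cat.), MeOH/THF, rt, argon
Reagents that add atoms: mCPBA, OOC(=O)c1cccc(Cl)c1
Why: Baeyer–Villiger (Dakin-type) oxidation in which the 2,6-dimethoxy-4-aryloxyphenyl group migrates readily, so one equivalent of peracid at 0 °C should be consumed by the aldehyde before it touches the electron-rich rings, and methanolysis then unveils the D4 hydroxyl.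

Step 11
Reactants: 19 4-{6-[2,3-dimethoxy-5-(2,4,6-trimethoxyphenoxy)phenoxy]-2,3,4-trimethoxyphenoxy}-2,6-dimethoxyphenol; 16 4-fluoro-2,6-dimethoxybenzaldehyde
Product: 20 4-(4-{6-[2,3-dimethoxy-5-(2,4,6-trimethoxyphenoxy)phenoxy]-2,3,4-trimethoxyphenoxy}-2,6-dimethoxyphenoxy)-2,6-dimethoxybenzaldehyde
Conditions: 16 (1.5 equiv), Cs2CO3, DMSO, 110–120 °C, argon
Reagents that add atoms: none
Why: A second SNAr of the same kind, in which the 2,6-dimethoxyphenoxide of 19, similar in bulk and nucleophilicity to that of 8, attacks the open para C–F carbon, while rings A to D carry no acceptor any more and their ether bridges cannot exchange.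

Step 12
Reactants: 20 4-(4-{6-[2,3-dimethoxy-5-(2,4,6-trimethoxyphenoxy)phenoxy]-2,3,4-trimethoxyphenoxy}-2,6-dimethoxyphenoxy)-2,6-dimethoxybenzaldehyde
Product: 22 4-(4-{6-[2,3-dimethoxy-5-(2,4,6-trimethoxyphenoxy)phenoxy]-2,3,4-trimethoxyphenoxy}-2,6-dimethoxyphenoxy)-2,6-dimethoxyphenol, via ring E aryl formate 21 (not isolated)
Conditions: mCPBA (1.1 equiv), CH2Cl2, 0 °C; aq. Na2S2O3/NaHCO3 wash; then K2CO3 (cat.), MeOH/THF, rt, argon
Reagents that add atoms: mCPBA, OOC(=O)c1cccc(Cl)c1
Why: The third Baeyer–Villiger (Dakin-type) oxidation follows the pattern of steps 6 and 10 and installs the E4 oxygen, which may stay free because only the deprotection follows.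

Step 13
Reactants: 22 4-(4-{6-[2,3-dimethoxy-5-(2,4,6-trimethoxyphenoxy)phenoxy]-2,3,4-trimethoxyphenoxy}-2,6-dimethoxyphenoxy)-2,6-dimethoxyphenol
Product: 23 5-(4-{6-[2,3-dihydroxy-5-(2,4,6-trihydroxyphenoxy)phenoxy]-2,3,4-trihydroxyphenoxy}-2,6-dihydroxyphenoxy)benzene-1,2,3-triol (CNP0228612.0)
Conditions: BBr3 (about 2 equiv per OMe), CH2Cl2, −78 °C to rt; then H2O, 0 °C, argon
Reagents that add atoms: none
Why: Lewis acid mediated aryl methyl ether cleavage, in which BBr3 binds each methoxy oxygen and bromide attacks the methyl carbon by SN2, a path closed to the diaryl ether oxygens because they bear no sp3 carbon, so the four bridges survive and hydrolysis of the borates gives the thirteen free hydroxyls.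

**Compound list**
1 | 2,3,4-trimethoxyphenol | COc1ccc(O)c(OC)c1OC | starting material
2 | 6-(hydroxymethyl)-2,3,4-trimethoxyphenol (present as its magnesium salt) | OCc1cc(OC)c(OC)c(OC)c1O | intermediate
3 | 2-hydroxy-3,4,5-trimethoxybenzaldehyde | O=Cc1cc(OC)c(OC)c(OC)c1O | intermediate
4 | 2-(benzyloxy)-3,4,5-trimethoxybenzaldehyde | O=Cc1cc(OC)c(OC)c(OC)c1OCc1ccccc1 | intermediate
5 | 2-(benzyloxy)-3,4,5-trimethoxyphenyl formate | O=COc1cc(OC)c(OC)c(OC)c1OCc1ccccc1 | intermediate
6 | 2-(benzyloxy)-3,4,5-trimethoxyphenol | Oc1cc(OC)c(OC)c(OC)c1OCc1ccccc1 | intermediate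
7 | 2,4,6-trifluorobenzaldehyde | O=Cc1c(F)cc(F)cc1F | starting material
8 | 2,4,6-trimethoxyphenol | COc1cc(OC)c(O)c(OC)c1 | starting material
9 | 2,6-difluoro-4-(2,4,6-trimethoxyphenoxy)benzaldehyde | O=Cc1c(F)cc(Oc2c(OC)cc(OC)cc2OC)cc1F | intermediate
10 | 2-[2-(benzyloxy)-3,4,5-trimethoxyphenoxy]-6-fluoro-4-(2,4,6-trimethoxyphenoxy)benzaldehyde | O=Cc1c(F)cc(Oc2c(OC)cc(OC)cc2OC)cc1Oc1cc(OC)c(OC)c(OC)c1OCc1ccccc1 | intermediate
11 | 2-[2-(benzyloxy)-3,4,5-trimethoxyphenoxy]-6-methoxy-4-(2,4,6-trimethoxyphenoxy)benzaldehyde | O=Cc1c(OC)cc(Oc2c(OC)cc(OC)cc2OC)cc1Oc1cc(OC)c(OC)c(OC)c1OCc1ccccc1 | intermediate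
12 | 2-[2-(benzyloxy)-3,4,5-trimethoxyphenoxy]-6-methoxy-4-(2,4,6-trimethoxyphenoxy)phenyl formate | O=COc1c(OC)cc(Oc2c(OC)cc(OC)cc2OC)cc1Oc1cc(OC)c(OC)c(OC)c1OCc1ccccc1 | intermediate
13 | 2-[2-(benzyloxy)-3,4,5-trimethoxyphenoxy]-6-methoxy-4-(2,4,6-trimethoxyphenoxy)phenol | Oc1c(OC)cc(Oc2c(OC)cc(OC)cc2OC)cc1Oc1cc(OC)c(OC)c(OC)c1OCc1ccccc1 | intermediate
14 | 2-(benzyloxy)-1-[2,3-dimethoxy-5-(2,4,6-trimethoxyphenoxy)phenoxy]-3,4,5-trimethoxybenzene | COc1c(OC)cc(Oc2c(OC)cc(OC)cc2OC)cc1Oc1cc(OC)c(OC)c(OC)c1OCc1ccccc1 | intermediate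
15 | 6-[2,3-dimethoxy-5-(2,4,6-trimethoxyphenoxy)phenoxy]-2,3,4-trimethoxyphenol | COc1c(OC)cc(Oc2c(OC)cc(OC)cc2OC)cc1Oc1cc(OC)c(OC)c(OC)c1O | intermediate
16 | 4-fluoro-2,6-dimethoxybenzaldehyde | COc1cc(F)cc(OC)c1C=O | starting material
17 | 4-{6-[2,3-dimethoxy-5-(2,4,6-trimethoxyphenoxy)phenoxy]-2,3,4-trimethoxyphenoxy}-2,6-dimethoxybenzaldehyde | COc1c(OC)cc(Oc2c(OC)cc(OC)cc2OC)cc1Oc1cc(OC)c(OC)c(OC)c1Oc1cc(OC)c(C=O)c(OC)c1 | intermediate
18 | 4-{6-[2,3-dimethoxy-5-(2,4,6-trimethoxyphenoxy)phenoxy]-2,3,4-trimethoxyphenoxy}-2,6-dimethoxyphenyl formate | COc1c(OC)cc(Oc2c(OC)cc(OC)cc2OC)cc1Oc1cc(OC)c(OC)c(OC)c1Oc1cc(OC)c(OC=O)c(OC)c1 | intermediate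
19 | 4-{6-[2,3-dimethoxy-5-(2,4,6-trimethoxyphenoxy)phenoxy]-2,3,4-trimethoxyphenoxy}-2,6-dimethoxyphenol | COc1c(OC)cc(Oc2c(OC)cc(OC)cc2OC)cc1Oc1cc(OC)c(OC)c(OC)c1Oc1cc(OC)c(O)c(OC)c1 | intermediate
20 | 4-(4-{6-[2,3-dimethoxy-5-(2,4,6-trimethoxyphenoxy)phenoxy]-2,3,4-trimethoxyphenoxy}-2,6-dimethoxyphenoxy)-2,6-dimethoxybenzaldehyde | COc1c(OC)cc(Oc2c(OC)cc(OC)cc2OC)cc1Oc1cc(OC)c(OC)c(OC)c1Oc1cc(OC)c(Oc2cc(OC)c(C=O)c(OC)c2)c(OC)c1 | intermediate
21 | 4-(4-{6-[2,3-dimethoxy-5-(2,4,6-trimethoxyphenoxy)phenoxy]-2,3,4-trimethoxyphenoxy}-2,6-dimethoxyphenoxy)-2,6-dimethoxyphenyl formate | COc1c(OC)cc(Oc2c(OC)cc(OC)cc2OC)cc1Oc1cc(OC)c(OC)c(OC)c1Oc1cc(OC)c(Oc2cc(OC)c(OC=O)c(OC)c2)c(OC)c1 | intermediate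
22 | 4-(4-{6-[2,3-dimethoxy-5-(2,4,6-trimethoxyphenoxy)phenoxy]-2,3,4-trimethoxyphenoxy}-2,6-dimethoxyphenoxy)-2,6-dimethoxyphenol | COc1c(OC)cc(Oc2c(OC)cc(OC)cc2OC)cc1Oc1cc(OC)c(OC)c(OC)c1Oc1cc(OC)c(Oc2cc(OC)c(O)c(OC)c2)c(OC)c1 | intermediate
23 | 5-(4-{6-[2,3-dihydroxy-5-(2,4,6-trihydroxyphenoxy)phenoxy]-2,3,4-trihydroxyphenoxy}-2,6-dihydroxyphenoxy)benzene-1,2,3-triol (CNP0228612.0) | Oc1cc(O)c(Oc2cc(O)c(O)c(Oc3cc(O)c(O)c(O)c3Oc3cc(O)c(Oc4cc(O)c(O)c(O)c4)c(O)c3)c2)c(O)c1 | target

**Total step count:** 13. **Longest linear sequence:** 13 steps (1 to 23); 7, 8 and 16 enter as purchased components.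

**Steps most likely to fail**

Step 4. Site selectivity may erode. Part of the first phenoxide may add ortho to the formyl group, or a second phenoxide may add before all of 7 is consumed, and the isomeric ethers would then be carried into the second substitution.
The fallback sets out from 8 and comes back at 9. It fixes the A–O–B1 bond before the formyl group exists.
- Compound 8 is joined to 1-bromo-3,5-difluorobenzene by a copper-catalysed Ullmann ether synthesis (CuI, picolinic acid, K3PO4, DMSO, 90 °C, argon) to give 2-(3,5-difluorophenoxy)-1,3,5-trimethoxybenzene F1.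
- Lithium diisopropylamide in THF at −78 °C removes the most acidic hydrogen, the one between the two fluorines, and a DMF quench with aqueous work-up gives 9 as the only possible regioisomer.
- Isolated 9 then undergoes the second half of step 4 with 6.

Step 9. The addition step may stall. The doubly flanked C2 phenoxide meets a fluoroarene whose formyl acceptor is weakened by two ortho methoxy donors, and long heating in basic DMSO can degrade the aldehyde partner and oxidise the phenoxide.
The fallback sets out from 15 and comes back at 17. It brings in ring D as the far more electrophilic 7 and adds the methoxy groups afterwards.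
- Compound 15 and 7 (Cs2CO3, DMF, 0 °C to rt) should react at the para fluorine, as the bulky phenoxide did in step 4, to give 4-{6-[2,3-dimethoxy-5-(2,4,6-trimethoxyphenoxy)phenoxy]-2,3,4-trimethoxyphenoxy}-2,6-difluorobenzaldehyde F2.
- Excess NaOMe in MeOH/THF at 50 °C replaces both ortho fluorines to give 17.

Step 13. Cleavage of the twelve ethers may stay incomplete as borate aggregates fall out of solution, and the pyrogallol-type rings may oxidise in air during aqueous isolation.
The fallback sets out from 22 and comes back at 23. It uses a derivatise, purify and release sequence.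
- After the BBr3 treatment and quench, the crude polyphenol is not purified. It is acetylated at once (Ac2O, pyridine, rt) to 5-(4-{6-[2,3-diacetoxy-5-(2,4,6-triacetoxyphenoxy)phenoxy]-2,3,4-triacetoxyphenoxy}-2,6-diacetoxyphenoxy)benzene-1,2,3-triyl triacetate F3.
- F3 is air-stable and can be chromatographed, so partly methylated material can be separated from it.
- Acid-catalysed methanolysis (HCl, degassed MeOH, argon, rt) then releases 23 without exposing it to base.

**Further compounds**
F1 | step 4 | 2-(3,5-difluorophenoxy)-1,3,5-trimethoxybenzene | COc1cc(OC)c(Oc2cc(F)cc(F)c2)c(OC)c1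
F2 | step 9 | 4-{6-[2,3-dimethoxy-5-(2,4,6-trimethoxyphenoxy)phenoxy]-2,3,4-trimethoxyphenoxy}-2,6-difluorobenzaldehyde | COc1c(OC)cc(Oc2c(OC)cc(OC)cc2OC)cc1Oc1cc(OC)c(OC)c(OC)c1Oc1cc(F)c(C=O)c(F)c1
F3 | step 13 | 5-(4-{6-[2,3-diacetoxy-5-(2,4,6-triacetoxyphenoxy)phenoxy]-2,3,4-triacetoxyphenoxy}-2,6-diacetoxyphenoxy)benzene-1,2,3-triyl triacetate | CC(=O)Oc1cc(OC(C)=O)c(Oc2cc(OC(C)=O)c(OC(C)=O)c(Oc3cc(OC(C)=O)c(OC(C)=O)c(OC(C)=O)c3Oc3cc(OC(C)=O)c(Oc4cc(OC(C)=O)c(OC(C)=O)c(OC(C)=O)c4)c(OC(C)=O)c3)c2)c(OC(C)=O)c1
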